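**Retrosynthetic overview**

- The strategy rests on ring B: the C8 tertiary carbinol and C12 (carried as an ester carbonyl) are 1,4-related through C9 and C11. This dissonant pair is disconnected at C8–C9 by reversing the polarity of the C8 carbonyl (ketyl) towards C9 of an enoate.
- C12–C13 is cut next (B-alkyl Suzuki coupling) to an (E)-alkenyl iodide made from geranylacetone. The C3 ketone travels as a dioxolane and the C8 hydroxyl as a triethylsilyl ether.
- The ring-B precursor is a ring A cyclohexane with trans C5 (3-oxobutyl) and C10 (acrylate) arms. It comes from an enantioselective Diels–Alder reaction of (E)-2-methylhepta-2,6-dienal that sets C10 and C5 together, then C4 gem-dimethylation through the enone and Wacker unmasking of C8.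
- Ring order: ring A (Diels–Alder, step 2), then ring B (ketyl–olefin closure, step 8); the side chain is attached last.

Key step: step 8

**Remarks**

- Numbering: terpenoid numbering is used for all compounds (ring A = C1–C5 and C10; ring B = C5–C10; C11 and C12 on C9). β is the face of the C10 methyl group. The target is 5α-H, 10β-Me, 9α-H (9β side chain), 8α-OH, 8β-Me, i.e. (5R,8R,9R,10S).
- Assumption: the sense of induction of the chromium–salen catalyst with enal 3 is taken to follow that of simple α-substituted acroleins. The antipode that gives adduct 5 as drawn is written as (R,R); if a first run shows the opposite sense, the mirror-image catalyst, equally available, is used.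

**Route**

Step 1
Reactants: 1 pent-4-enal; 2 2-(triphenylphosphoranylidene)propanal
Product: 3 (E)-2-methylhepta-2,6-dienal
Conditions: toluene, 90 °C
Reagents that add atoms: none
Why: Wittig olefination with a stabilised α-formyl ylide gives the (E)-trisubstituted enal, and the unhindered saturated aldehyde 1 reacts far faster than the conjugated product aldehyde.

Step 2
Reactants: 3 (E)-2-methylhepta-2,6-dienal; 4 (E)-1-(dimethylamino)-3-(tert-butyldimethylsilyloxy)buta-1,3-diene
Product: 5 Diels–Alder adduct, 6-(but-3-enyl)-4-(tert-butyldimethylsilyloxy)-2-(dimethylamino)-1-methylcyclohex-3-ene-1-carbaldehyde (C10: Me β, CHO α; C5: butenyl β, H α; C1: NMe2 α)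
Conditions: (R,R)-(salen)CrCl (10 mol %; salen = N,N′-bis(3,5-di-tert-butylsalicylidene)cyclohexane-1,2-diaminate, trivalent chromium), 4 Å MS, CH2Cl2, −40 → 0 °C
Reagents that add atoms: none
Why: Lewis acid-catalysed enantioselective Diels–Alder reaction of an electron-rich 1-amino-3-siloxydiene with an α-substituted enal, here a β-alkylated member of that class: the CH2 terminus of 4 bonds to the enal β-carbon (C5) and the aminated terminus to the α-carbon (C10), suprafacial addition to the (E)-enal places the C10 methyl cis to the C5 butenyl arm and the formyl group trans to it, and attack on one face of the chromium-bound aldehyde sets C10 and C5 together in the absolute sense; the C1 amino centre (endo, cis to CHO) is removed in step 3.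

Step 3
Reactants: 5 Diels–Alder adduct
Product: 7 enone ethyl (E)-3-[6-(but-3-enyl)-1-methyl-4-oxocyclohex-2-enyl]acrylate (C1=C2 enone; 10β-Me; 5β-butenyl), via olefinated cycloadduct 6 (not isolated)
Conditions: (EtO)2P(O)CH2CO2Et, NaH, THF, 0 °C → rt; then 48% aq. HF, MeCN, 0 °C → rt
Reagents that add atoms: triethyl phosphonoacetate, CCOC(=O)CP(=O)(OCC)OCC
Why: Horner–Wadsworth–Emmons olefination of the non-enolisable neopentyl aldehyde gives the (E)-enoate, and HF then cleaves the silyl enol ether to a β-amino ketone that loses dimethylamine by E1cB elimination, leaving C10 and C5 untouched.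

Step 4
Reactants: 7 enone
Product: 9 4,4-dimethyl enone ethyl (E)-3-[6-(but-3-enyl)-1,5,5-trimethyl-4-oxocyclohex-2-enyl]acrylate, via monomethyl enone 8 (not isolated)
Conditions: LiN(SiMe3)2 (1.1 equiv), THF, −78 °C, then MeI, → 0 °C; recool, LiN(SiMe3)2 (1.3 equiv), then MeI (excess), −78 °C → rt
Reagents that add atoms: iodomethane, CI
Why: Enolate alkylation: because C10 is quaternary the enone can be deprotonated only at C4 (α′), so two deprotonation/methylation cycles place both methyl groups on C4, and the second erases the transient C4 stereocentre.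

Step 5
Reactants: 9 4,4-dimethyl enone
Product: 10 saturated ketone ethyl (E)-3-[2-(but-3-enyl)-1,3,3-trimethyl-4-oxocyclohexyl]acrylate
Conditions: [(Ph3P)CuH]6 (limiting hydride, monovalent copper), H2O (2 equiv), degassed benzene, rt
Reagents that add atoms: none
Why: Copper hydride conjugate reduction: the phosphine-ligated hydride adds to C1 of the cyclohexenone, the more electrophilic of the two acceptors, while the ester-conjugated alkene beside quaternary C10 and the isolated terminal alkene are expected to remain when the hydride is kept limiting.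

Step 6
Reactants: 10 saturated ketone
Product: 11 ketal ethyl (E)-3-[7-(but-3-enyl)-6,6,8-trimethyl-1,4-dioxaspiro[4.5]decan-8-yl]acrylate
Conditions: Me3SiOCH2CH2OSiMe3, TMSOTf (cat.), CH2Cl2, −78 → −20 °C
Reagents that add atoms: 1,2-bis(trimethylsilyloxy)ethane, C[Si](C)(C)OCCO[Si](C)(C)C
Why: Silyl triflate-catalysed ketalisation with the bis-silyl ether of ethylene glycol converts hindered ketones next to quaternary carbons and leaves the enoate and the alkene alone; C3 is the only ketone present.

Step 7
Reactants: 11 ketal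
Product: 12 keto enoate ethyl (E)-3-[6,6,8-trimethyl-7-(3-oxobutyl)-1,4-dioxaspiro[4.5]decan-8-yl]acrylate (10β-Me, 10α-acrylate arm, 5β-oxobutyl arm, 5α-H)
Conditions: PdCl2 (10 mol %), Cu(OAc)2·H2O (20 mol %), O2 (1 atm), DMA/H2O 7:1, rt
Reagents that add atoms: water, O
Why: Wacker oxidation: Markovnikov hydroxypalladation of the monosubstituted alkene gives the C8 methyl ketone, the electron-poor enoate alkene is not oxidised, and the acetate-buffered copper co-oxidant keeps the medium mild enough for the dioxolane.

Step 8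
Reactants: 12 keto enoate
Product: 13 bicyclic hydroxy ester, ethyl (3,3-ethylenedioxy-8α-hydroxy-4,4,8β,10β-tetramethyl-trans-decalin-9β-yl)acetate (5α-H, 9α-H)
Conditions: SmI2 (2.5 equiv, divalent samarium), HMPA (10 equiv), t-BuOH (2 equiv), THF (0.01 M), −78 → 0 °C; pH 7 buffer at 0 °C
Reagents that add atoms: none
Why: SmI2 activated by HMPA transfers one electron to the C8 methyl ketone; the carbon of the resulting samarium ketyl, now nucleophilic, adds to the enoate β-carbon C9, and the α-ester radical is reduced by a second SmI2 to a samarium enolate (trivalent samarium) that t-BuOH protonates at C11. The closest known reaction type is the SmI2-mediated ketyl–olefin reductive cyclisation of ketones onto α,β-unsaturated esters. Ring B is closed in the 6-exo-trig mode. C9 is controlled by a chair transition state built on the trans C5 and C10 arms of the ring A chair, in which the (E)-enoate lies pseudo-equatorial so that C11 ends up β and H-9 α; C8 is controlled by the size of the HMPA-solvated O–Sm group, which takes the equatorial α position and leaves the small methyl group axial and β. The step needs chemoselective electron transfer at C8 and the 8,9-anti relationship: the dioxolane masking C3 secures the first, and the ring A template with its axial C10 methyl, which disfavours an axial O–Sm, secures the second.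

Step 9
Reactants: 13 bicyclic hydroxy ester
Product: 14 8α-triethylsilyloxy ester
Conditions: TESOTf (1.5 equiv), 2,6-lutidine (3 equiv), CH2Cl2, −78 → 0 °C
Reagents that add atoms: triethylsilyl trifluoromethanesulfonate, CC[Si](CC)(CC)OS(=O)(=O)C(F)(F)F
Why: Silylation of the hindered tertiary C8 alcohol with a silyl triflate and a non-nucleophilic base, carried out directly on the hydroxy ester so that the hydroxyl can no longer close onto C12 as a lactone or, later, as a cyclic ether.

Step 10
Reactants: 14 8α-triethylsilyloxy ester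
Product: 15 C12 primary alcohol (8α-OTES, C3 dioxolane)
Conditions: LiAlH4, Et2O, 0 °C
Reagents that add atoms: none
Why: Hydride reduction of the ester to the primary C12 alcohol with LiAlH4, to which the silyl ether and the dioxolane are inert.

Step 11
Reactants: 15 C12 primary alcohol
Product: 16 C12 iodide (8α-OTES, C3 dioxolane)
Conditions: I2, PPh3, imidazole, CH2Cl2, 0 °C → rt
Reagents that add atoms: iodine, II
Why: Appel-type iodination: the primary alkoxyphosphonium ion is displaced by iodide in an SN2 step while the tertiary oxygen is blocked as its silyl ether.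

Step 12
Reactants: 17 (E)-geranylacetone
Product: 19 (E)-6,10-dimethylundeca-5,9-dien-1-yne, via enol diethyl phosphate 18 (not isolated)
Conditions: LiN(i-Pr)2 (1.05 equiv), THF, −78 °C; ClP(O)(OEt)2, −78 °C → rt; then LiN(i-Pr)2 (2.3 equiv), THF, −78 °C → rt
Reagents that add atoms: none
Why: Kinetic deprotonation on the methyl side and O-phosphorylation give the terminal enol phosphate, from which further base eliminates phosphate to the terminal alkyne (methyl ketone to alkyne conversion); the trisubstituted alkenes are spectators and keep their geometry.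

Step 13
Reactants: 19 (E)-6,10-dimethylundeca-5,9-dien-1-yne
Product: 21 (1E,5E)-1-iodo-2,6,10-trimethylundeca-1,5,9-triene, via dimethylalkenylalane 20 (not isolated)
Conditions: Me3Al (2 equiv), Cp2ZrCl2 (0.25 equiv), ClCH2CH2Cl, rt; then I2, THF, −30 → 0 °C
Reagents that add atoms: trimethylaluminium, C[Al](C)C; iodine, II
Why: Zirconium-catalysed carboalumination (Negishi carboalumination): syn addition of methyl and aluminium across the terminal alkyne, with aluminium on the terminal carbon, followed by iodinolysis with retention, fixes the (E)-geometry of the new trisubstituted alkene.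

Step 14
Reactants: 16 C12 iodide; 21 (1E,5E)-1-iodo-2,6,10-trimethylundeca-1,5,9-triene
Product: 24 coupled ketal silyl ether (full carbon skeleton; C3 dioxolane, 8α-OTES), via alkyllithium 22 (not isolated), via lithium alkylmethoxyborate 23 (not isolated)
Conditions: t-BuLi (2.1 equiv), Et2O, −78 °C; B-methoxy-9-BBN (2.3 equiv), THF, −78 °C → rt; then 21, PdCl2(dppf) (5 mol %; dppf = 1,1′-bis(diphenylphosphino)ferrocene), AsPh3, 3 M aq. K3PO4, DMF, rt
Reagents that add atoms: none
Why: B-alkyl Suzuki–Miyaura coupling: iodine–lithium exchange and capture by the borinate give a B-alkyl borate that transfers its primary alkyl group to palladium after oxidative addition of alkenyl iodide 21, forming C12–C13 with retention of the (E)-alkene geometry.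

Step 15
Reactants: 24 coupled ketal silyl ether
Product: 25 target, (4aS,5R,6R,8aR)-6-hydroxy-1,1,4a,6-tetramethyl-5-[(3E,7E)-4,8,12-trimethyltrideca-3,7,11-trienyl]octahydronaphthalen-2(1H)-one
Conditions: 1 M aq. HCl, THF, 0 °C → rt
Reagents that add atoms: water, O
Why: Acid hydrolysis removes the dioxolane (water supplies the C3 carbonyl oxygen) and the tertiary triethylsilyl ether in one operation, under conditions too mild to dehydrate the tertiary alcohol or protonate the trisubstituted alkenes.

**Compound list**

1 | pent-4-enal | C=CCCC=O | starting material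
2 | 2-(triphenylphosphoranylidene)propanal | CC(C=O)=P(c1ccccc1)(c1ccccc1)c1ccccc1 | starting material
3 | (E)-2-methylhepta-2,6-dienal | C=CCC/C=C(\C)C=O | intermediate
4 | (E)-1-(dimethylamino)-3-(tert-butyldimethylsilyloxy)buta-1,3-diene | CN(C)/C=C/C(=C)O[Si](C)(C)C(C)(C)C | starting material
5 | Diels–Alder adduct: 6-(but-3-enyl)-4-(tert-butyldimethylsilyloxy)-2-(dimethylamino)-1-methylcyclohex-3-ene-1-carbaldehyde (Me cis to butenyl, CHO trans to butenyl and cis to NMe2) | O=C[C@@]1(C)[C@@H](N(C)C)C=C(O[Si](C)(C)C(C)(C)C)C[C@@H]1CCC=C | intermediate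
6 | olefinated cycloadduct: ethyl (E)-acrylate on C10 of the amino silyl enol ether | CCOC(=O)/C=C/[C@@]1(C)[C@@H](N(C)C)C=C(O[Si](C)(C)C(C)(C)C)C[C@@H]1CCC=C | intermediate (not isolated)
7 | enone: ethyl (E)-3-[6-(but-3-enyl)-1-methyl-4-oxocyclohex-2-enyl]acrylate (10β-Me, 5β-butenyl) | CCOC(=O)/C=C/[C@@]1(C)C=CC(=O)C[C@@H]1CCC=C | intermediate
8 | monomethyl enone (C4 epimers) | CCOC(=O)/C=C/[C@@]1(C)C=CC(=O)C(C)[C@@H]1CCC=C | intermediate (not isolated)
9 | 4,4-dimethyl enone: ethyl (E)-3-[6-(but-3-enyl)-1,5,5-trimethyl-4-oxocyclohex-2-enyl]acrylate | CCOC(=O)/C=C/[C@@]1(C)C=CC(=O)C(C)(C)[C@@H]1CCC=C | intermediate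
10 | saturated ketone: ethyl (E)-3-[2-(but-3-enyl)-1,3,3-trimethyl-4-oxocyclohexyl]acrylate | CCOC(=O)/C=C/[C@@]1(C)CCC(=O)C(C)(C)[C@@H]1CCC=C | intermediate
11 | ketal: ethyl (E)-3-[7-(but-3-enyl)-6,6,8-trimethyl-1,4-dioxaspiro[4.5]decan-8-yl]acrylate | CCOC(=O)/C=C/[C@@]1(C)CCC2(OCCO2)C(C)(C)[C@@H]1CCC=C | intermediate
12 | keto enoate (key-step precursor): ethyl (E)-3-[6,6,8-trimethyl-7-(3-oxobutyl)-1,4-dioxaspiro[4.5]decan-8-yl]acrylate, arms trans | CCOC(=O)/C=C/[C@@]1(C)CCC2(OCCO2)C(C)(C)[C@@H]1CCC(C)=O | intermediate
13 | bicyclic hydroxy ester (key-step product): C3 dioxolane, 8α-OH, 8β-Me, 9β-CH2CO2Et, 10β-Me, 5α-H; (5R,8R,9R,10S) | CCOC(=O)C[C@@H]1[C@@]2(C)CCC3(OCCO3)C(C)(C)[C@@H]2CC[C@@]1(C)O | intermediate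
14 | 8α-triethylsilyloxy ester | CCOC(=O)C[C@@H]1[C@@]2(C)CCC3(OCCO3)C(C)(C)[C@@H]2CC[C@@]1(C)O[Si](CC)(CC)CC | intermediate
15 | C12 primary alcohol (8α-OTES, C3 dioxolane) | OCC[C@@H]1[C@@]2(C)CCC3(OCCO3)C(C)(C)[C@@H]2CC[C@@]1(C)O[Si](CC)(CC)CC | intermediate
16 | C12 iodide (8α-OTES, C3 dioxolane) | ICC[C@@H]1[C@@]2(C)CCC3(OCCO3)C(C)(C)[C@@H]2CC[C@@]1(C)O[Si](CC)(CC)CC | intermediate
17 | (E)-geranylacetone | CC(C)=CCC/C(C)=C/CCC(C)=O | starting material
18 | enol diethyl phosphate of geranylacetone (terminal) | CC(C)=CCC/C(C)=C/CCC(=C)OP(=O)(OCC)OCC | intermediate (not isolated)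
19 | (E)-6,10-dimethylundeca-5,9-dien-1-yne | CC(C)=CCC/C(C)=C/CCC#C | intermediate
20 | dimethyl[(1E,5E)-2,6,10-trimethylundeca-1,5,9-trienyl]alane | CC(C)=CCC/C(C)=C/CC/C(C)=C/[Al](C)C | intermediate (not isolated)
21 | (1E,5E)-1-iodo-2,6,10-trimethylundeca-1,5,9-triene | CC(C)=CCC/C(C)=C/CC/C(C)=C/I | intermediate
22 | C12 alkyllithium | [Li]CC[C@@H]1[C@@]2(C)CCC3(OCCO3)C(C)(C)[C@@H]2CC[C@@]1(C)O[Si](CC)(CC)CC | intermediate (not isolated)
23 | lithium B-alkyl-B-methoxy-9-borabicyclo[3.3.1]nonane borate | [Li+].CO[B-]1(CC[C@@H]2[C@@]3(C)CCC4(OCCO4)C(C)(C)[C@@H]3CC[C@@]2(C)O[Si](CC)(CC)CC)C5CCCC1CCC5 | intermediate (not isolated)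
24 | coupled ketal silyl ether (C3 dioxolane, 8α-OTES, all-E side chain) | CC(C)=CCC/C(C)=C/CC/C(C)=C/CC[C@@H]1[C@@]2(C)CCC3(OCCO3)C(C)(C)[C@@H]2CC[C@@]1(C)O[Si](CC)(CC)CC | intermediate
25 | CNP0158964.2, (4aS,5R,6R,8aR)-6-hydroxy-1,1,4a,6-tetramethyl-5-[(3E,7E)-4,8,12-trimethyltrideca-3,7,11-trienyl]octahydronaphthalen-2(1H)-one | CC(C)=CCC/C(C)=C/CC/C(C)=C/CC[C@@H]1[C@@]2(C)CCC(=O)C(C)(C)[C@@H]2CC[C@@]1(C)O | target

**Step count**

Total: 15 steps. Longest linear sequence: 13 steps (steps 1–11, 14, 15); steps 12 and 13 form the side-chain branch.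

**Steps most likely to fail**

1. Step 8 (key step). The ketyl may be reduced on to the secondary alcohol or dimerise before it closes the ring, or it may add with the wrong topicity at C8, since the favoured chair must place a methyl group 1,3-diaxial to the C10 methyl.
Fallback, from 11, rejoining at 24: ring B is closed with normal polarity, C9 acting as the nucleophilic γ-carbon of an allylmetal.
   - Ester 11 is reduced with i-Bu2AlH (CH2Cl2, −78 °C) to the (E)-allylic alcohol F1.
   - The terminal alkene is oxidised under the conditions of step 7 to the keto allylic alcohol F2.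
   - CBr4/PPh3 (CH2Cl2, 0 °C) gives the keto allylic bromide F3.
   - CrCl2 (divalent chromium, THF, rt) forms an allylchromium species that adds through C9 to the C8 ketone (intramolecular Nozaki–Hiyama allylation) in a cyclic chair transition state, and should give the 8α-hydroxy-9β-vinyl bicycle F4.
   - TESOTf/2,6-lutidine gives the vinyl silyl ether F5.
   - Hydroboration of the vinyl group with 9-BBN-H (THF, rt) gives the B-alkyl-9-BBN borane F6, which is coupled with iodide 21 under the palladium conditions of step 14 to give 24.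

2. Step 2. The β-substituted enal is a bulkier and weaker ligand for chromium than simple α-substituted acroleins, so turnover may be slow and the uncatalysed background cycloaddition may erode the enantiomeric purity.
Fallback, from 3, rejoining at 7: asymmetric induction is moved from the catalyst to a C2-symmetric auxiliary on the diene.
   - (2S,5S)-2,5-Diphenylpyrrolidine is condensed with 4-methoxybut-3-en-2-one to the vinylogous amide F7.
   - O-Silylation (KN(SiMe3)2, TBSCl, THF, −78 °C) gives the chiral aminosiloxydiene F8.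
   - Thermal cycloaddition with enal 3 (toluene, rt → 60 °C) should give the auxiliary-bearing cycloadduct F9 under auxiliary control.
   - Horner–Wadsworth–Emmons olefination as in step 3 gives the olefinated auxiliary adduct F10, and HF/MeCN then releases the auxiliary and gives enone 7.
   - The (2S,5S) auxiliary is written; the antipode that matches the required sense is fixed by a trial run.

3. Step 5. Hydride transfer to the enoate may compete with transfer to the enone, because both acceptors sit on the same quaternary carbon and differ only in electrophilicity.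
Fallback, from 9, rejoining at 11: no discrimination is asked for; both conjugated alkenes are reduced and the enoate is rebuilt.
   - Enone 9 is treated with excess [(Ph3P)CuH]6 (or catalytic Cu(OAc)2 with 1,2-bis(diphenylphosphino)benzene and polymethylhydrosiloxane) to give the saturated keto ester F11.
   - Ketalisation as in step 6 gives the saturated ketal ester F12.
   - LiN(i-Pr)2 (THF, −78 °C) followed by PhSeBr gives the α-phenylselanyl ester F13.
   - H2O2/pyridine (CH2Cl2, 0 °C) oxidises selenium and triggers syn-elimination towards C9, the only β-carbon bearing hydrogen, returning (E)-enoate 11.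

**Further compounds**

F1 | step 8 | (E)-allylic alcohol from 11 (C12 CH2OH, C3 dioxolane, 5β-butenyl) | OC/C=C/[C@@]1(C)CCC2(OCCO2)C(C)(C)[C@@H]1CCC=C
F2 | step 8 | keto allylic alcohol (C8 methyl ketone) | OC/C=C/[C@@]1(C)CCC2(OCCO2)C(C)(C)[C@@H]1CCC(C)=O
F3 | step 8 | keto allylic bromide | BrC/C=C/[C@@]1(C)CCC2(OCCO2)C(C)(C)[C@@H]1CCC(C)=O
F4 | step 8 | 8α-hydroxy-9β-vinyl bicycle (C3 dioxolane) | C=C[C@@H]1[C@@]2(C)CCC3(OCCO3)C(C)(C)[C@@H]2CC[C@@]1(C)O
F5 | step 8 | 8α-triethylsilyloxy-9β-vinyl bicycle | C=C[C@@H]1[C@@]2(C)CCC3(OCCO3)C(C)(C)[C@@H]2CC[C@@]1(C)O[Si](CC)(CC)CC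
F6 | step 8 | B-alkyl-9-borabicyclo[3.3.1]nonane (boron on C12) | B1(CC[C@@H]2[C@@]3(C)CCC4(OCCO4)C(C)(C)[C@@H]3CC[C@@]2(C)O[Si](CC)(CC)CC)C5CCCC1CCC5
F7 | step 2 | (E)-4-[(2S,5S)-2,5-diphenylpyrrolidin-1-yl]but-3-en-2-one | CC(=O)/C=C/N1[C@H](c2ccccc2)CC[C@H]1c3ccccc3
F8 | step 2 | (E)-1-[(2S,5S)-2,5-diphenylpyrrolidin-1-yl]-3-(tert-butyldimethylsilyloxy)buta-1,3-diene | C=C(O[Si](C)(C)C(C)(C)C)/C=C/N1[C@H](c2ccccc2)CC[C@H]1c3ccccc3
F9 | step 2 | auxiliary-bearing cycloadduct (aldehyde) | O=C[C@@]1(C)[C@@H](N2[C@H](c3ccccc3)CC[C@H]2c4ccccc4)C=C(O[Si](C)(C)C(C)(C)C)C[C@@H]1CCC=C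
F10 | step 2 | olefinated auxiliary adduct (ethyl (E)-acrylate) | CCOC(=O)/C=C/[C@@]1(C)[C@@H](N2[C@H](c3ccccc3)CC[C@H]2c4ccccc4)C=C(O[Si](C)(C)C(C)(C)C)C[C@@H]1CCC=C
F11 | step 5 | saturated keto ester, ethyl 3-[2-(but-3-enyl)-1,3,3-trimethyl-4-oxocyclohexyl]propanoate | CCOC(=O)CC[C@@]1(C)CCC(=O)C(C)(C)[C@@H]1CCC=C
F12 | step 5 | saturated ketal ester | CCOC(=O)CC[C@@]1(C)CCC2(OCCO2)C(C)(C)[C@@H]1CCC=C
F13 | step 5 | α-phenylselanyl ester (epimers at C11) | CCOC(=O)C([Se]c1ccccc1)C[C@@]1(C)CCC2(OCCO2)C(C)(C)[C@@H]1CCC=C
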